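**Retrosynthetic overview**
1. Target 30 ⇐ diol 29 (selective primary acetylation) ⇐ bis-silyl ether 28 ⇐ ring ketone 27 (methylenation at C-9) ⇐ ring carbinol 26.
2. The only ring, the nine-membered carbocycle, is closed at C6–C7 by an intramolecular B-alkyl Suzuki–Miyaura macrocyclization of seco iodo-alkene 24; this also fixes the E ring alkene.
3. 24 ⇐ Evans syn-aldol of imide 20 with acrolein (sets C-1, brings C-9/C-8/C-7) ⇐ auxiliary-directed 1,4-addition of the dienyl-metal from bromide 17 to enoyl imide 10 (sets C-2).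
4. 10 ⇐ HWE of aldehyde 4 (from pent-4-yn-1-ol by carboalumination) with phosphonate 9; 17 ⇐ site-selective Suzuki coupling of (E)-dibromide 16 with alkenylboronate 13.

Notation: ring locants are C-1 (CO2Me), C-2 (side chain), C-5=C-6 (ring alkene), C-9 (methylidene). TBSO = tert-butyldimethylsilyloxy, TESO = triethylsilyloxy, 9-BBN = 9-borabicyclo[3.3.1]nonane, DMP = Dess–Martin periodinane. Equivalents and loadings are indicative.

**Route**

Step 1
Reactants: 1 pent-4-yn-1-ol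
Product: 3 (E)-5-iodo-4-methylpent-4-en-1-ol, via alkenylalane 2 (not isolated)
Conditions: AlMe3 (3 equiv), Cp2ZrCl2 (25 mol %), CH2Cl2, 0 °C to rt; then I2, THF, −30 to 0 °C
Reagents that add atoms: trimethylaluminium, C[Al](C)C; iodine, II
Why: Negishi zirconium-catalysed carboalumination adds methyl and aluminium syn across the alkyne with aluminium at the terminus, and iodinolysis with retention gives the (E)-iodoalkene that later becomes the E ring alkene.

Step 2
Reactants: 3 (E)-5-iodo-4-methylpent-4-en-1-ol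
Product: 4 (E)-5-iodo-4-methylpent-4-enal
Conditions: DMP, CH2Cl2, rt
Reagents that add atoms: none
Why: Dess–Martin oxidation stops cleanly at the aldehyde and does not touch the iodoalkene.

Step 3
Reactants: 5 (R)-4-benzyloxazolidin-2-one; 6 bromoacetyl bromide
Product: 8 (R)-4-benzyl-3-(bromoacetyl)oxazolidin-2-one, via lithiated oxazolidinone 7 (not isolated)
Conditions: n-BuLi, THF, −78 °C; then 6, −78 to 0 °C
Reagents that add atoms: none
Why: N-acylation of the lithium amide occurs at the acyl bromide, which is far more electrophilic than the alkyl bromide.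

Step 4
Reactants: 8 (R)-4-benzyl-3-(bromoacetyl)oxazolidin-2-one
Product: 9 diethyl {2-[(R)-4-benzyl-2-oxooxazolidin-3-yl]-2-oxoethyl}phosphonate
Conditions: P(OEt)3, neat, 80 °C
Reagents that add atoms: triethyl phosphite, CCOP(OCC)OCC
Why: Michaelis–Arbuzov reaction of the activated α-bromo imide gives the phosphonate with loss of bromoethane.

Step 5
Reactants: 4 (E)-5-iodo-4-methylpent-4-enal; 9 imide phosphonate
Product: 10 (R)-4-benzyl-3-[(2E,6E)-7-iodo-6-methylhepta-2,6-dienoyl]oxazolidin-2-one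
Conditions: LiCl, iPr2NEt, MeCN, rt
Reagents that add atoms: none
Why: Horner–Wadsworth–Emmons olefination under Masamune–Roush conditions gives the E-enoyl imide without harming the imide or the iodoalkene.

Step 6
Reactants: 11 2-methylbut-3-yn-2-ol
Product: 12 triethyl[(2-methylbut-3-yn-2-yl)oxy]silane
Conditions: Et3SiOTf, 2,6-lutidine, CH2Cl2, 0 °C
Reagents that add atoms: triethylsilyl triflate, CC[Si](CC)(CC)OS(=O)(=O)C(F)(F)F
Why: Silylation of the tertiary alcohol with the silyl triflate masks the only acidic proton before hydroboration and organolithium chemistry.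

Step 7
Reactants: 12 triethyl[(2-methylbut-3-yn-2-yl)oxy]silane
Product: 13 triethyl{[(3E)-2-methyl-4-(4,4,5,5-tetramethyl-1,3,2-dioxaborolan-2-yl)but-3-en-2-yl]oxy}silane
Conditions: pinacolborane, Cp2Zr(H)Cl (5 mol %), Et3N (10 mol %), neat, 60 °C
Reagents that add atoms: pinacolborane, [H]B1OC(C)(C)C(C)(C)O1
Why: Zirconocene-catalysed hydroboration of the terminal alkyne is syn and anti-Markovnikov, giving the (E)-alkenylboronate only.

Step 8
Reactants: 14 prop-2-yn-1-ol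
Product: 15 (E)-2,3-dibromoprop-2-en-1-ol
Conditions: Br2 (1.0 equiv), CH2Cl2, −20 to 0 °C, dark
Reagents that add atoms: bromine, BrBr
Why: Electrophilic anti-addition of bromine through a bromonium ion places the two bromides trans, which fixes the later C-2/side-chain geometry.

Step 9
Reactants: 15 (E)-2,3-dibromoprop-2-en-1-ol
Product: 16 tert-butyl{[(E)-2,3-dibromoprop-2-en-1-yl]oxy}dimethylsilane
Conditions: TBSCl, imidazole, CH2Cl2, 0 °C to rt
Reagents that add atoms: tert-butyldimethylsilyl chloride, CC(C)(C)[Si](C)(C)Cl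
Why: Standard silylation of the primary alcohol protects it for the organometallic steps and removes the minor Z isomer on chromatography.

Step 10
Reactants: 16 TBS ether of the (E)-dibromide; 13 (E)-alkenylboronate
Product: 17 (2E,4E)-2-bromo-1-(TBSO)-6-methyl-6-(TESO)hepta-2,4-diene
Conditions: Pd(PPh3)4 (5 mol %), aq K3PO4, THF, 45 °C, 13 (1.0 equiv) added slowly
Reagents that add atoms: none
Why: Suzuki–Miyaura coupling in which oxidative addition takes the unhindered terminal C–Br bond in preference to the internal one, and retention at both partners leaves the remaining bromide trans to the new (E)-alkenyl chain.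

Step 11
Reactants: 17 (2E,4E)-2-bromodiene; 10 enoyl imide
Product: 20 (R)-4-benzyl-3-{(3S,6E)-7-iodo-6-methyl-3-[(2Z,4E)-1-(TBSO)-6-methyl-6-(TESO)hepta-2,4-dien-2-yl]hept-6-enoyl}oxazolidin-2-one, via alkenyllithium 18 (not isolated), via alkenylmagnesium bromide 19 (not isolated)
Conditions: 17 (1.5 equiv), t-BuLi (3.0 equiv), Et2O, −78 °C; MgBr2·OEt2, −78 °C; CuBr·SMe2 (30 mol %), THF/Me2S; then 10, −78 to −30 °C; aq NH4Cl
Reagents that add atoms: none
Why: Bromine–lithium exchange and transmetalation proceed with retention of alkene geometry, and the copper-catalysed 1,4-addition to the magnesium-chelated syn-s-cis N-enoyl oxazolidinone occurs on the face opposite the benzyl group, which sets C-2 as S.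

Step 12
Reactants: 20 conjugate adduct imide; 21 acrolein
Product: 23 (R)-4-benzyl-3-{(2R,3S,6E)-2-[(1S)-1-hydroxyprop-2-en-1-yl]-7-iodo-6-methyl-3-[(2Z,4E)-1-(TBSO)-6-methyl-6-(TESO)hepta-2,4-dien-2-yl]hept-6-enoyl}oxazolidin-2-one, via dibutylboron enolate 22 (not isolated)
Conditions: Bu2BOTf, iPr2NEt, CH2Cl2, −78 to 0 °C; 21, −78 to 0 °C; pH 7 buffer, MeOH, H2O2, 0 °C
Reagents that add atoms: none
Why: Evans syn-aldol reaction in which the (Z)-boron enolate reacts through a Zimmerman–Traxler chair on the face dictated by the (R)-auxiliary, setting the ester-bearing carbon (the future C-1) as R; the carbinol centre is later oxidised.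

Step 13
Reactants: 23 syn-aldol imide
Product: 24 methyl (2R,3S,6E)-2-[(1S)-1-hydroxyprop-2-en-1-yl]-7-iodo-6-methyl-3-[(2Z,4E)-1-(TBSO)-6-methyl-6-(TESO)hepta-2,4-dien-2-yl]hept-6-enoate
Conditions: MeMgBr, MeOH, CH2Cl2, 0 °C (MeOMgBr formed in situ)
Reagents that add atoms: methanol, CO
Why: Chelation-assisted transesterification of the β-hydroxy imide by bromomagnesium methoxide cleaves the exocyclic acyl group and releases the auxiliary without retro-aldol or epimerisation.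

Step 14
Reactants: 24 seco hydroxy ester
Product: 26 methyl (1R,2S,5E,9S)-9-hydroxy-5-methyl-2-[(2Z,4E)-1-(TBSO)-6-methyl-6-(TESO)hepta-2,4-dien-2-yl]cyclonon-5-ene-1-carboxylate, via bis-borane 25 (not isolated)
Conditions: 9-BBN (3 equiv), THF, rt; then slow addition to Pd(dppf)Cl2 (20 mol %), AsPh3, Cs2CO3, DMF/THF/H2O, 50 °C, 2 mM
Reagents that add atoms: none
Why: 9-BBN hydroborates only the monosubstituted alkene (anti-Markovnikov), and the intramolecular B-alkyl Suzuki–Miyaura coupling with the alkenyl iodide at high dilution closes the nine-membered ring at C6–C7 with retention of the E geometry and without touching a stereocentre.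

Step 15
Reactants: 26 ring carbinol
Product: 27 methyl (1R,2S,5E)-5-methyl-9-oxo-2-[(2Z,4E)-1-(TBSO)-6-methyl-6-(TESO)hepta-2,4-dien-2-yl]cyclonon-5-ene-1-carboxylate
Conditions: DMP, pyridine, CH2Cl2, 0 °C to rt; used crude at once
Reagents that add atoms: none
Why: Buffered Dess–Martin oxidation converts the secondary alcohol into the ketone under non-enolising conditions, so the C-1 centre is carried forward unchanged.

Step 16
Reactants: 27 ring β-keto ester
Product: 28 methyl (1R,2S,5E)-5-methyl-9-methylidene-2-[(2Z,4E)-1-(TBSO)-6-methyl-6-(TESO)hepta-2,4-dien-2-yl]cyclonon-5-ene-1-carboxylate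
Conditions: Cp2Ti(μ-Cl)(μ-CH2)AlMe2 (Tebbe reagent, 1.5 equiv), pyridine, THF/toluene, −40 to 0 °C; Na2SO4·10H2O quench
Reagents that add atoms: Tebbe reagent, C=[Ti](C1C=CC=C1)C1C=CC=C1.C[Al](C)Cl
Why: Tebbe methylenation uses a non-basic titanium methylidene that reacts with the ketone much faster than with the ester and should not deprotonate C-1, so the trans C-1/C-2 relationship is expected to survive.

Step 17
Reactants: 28 bis-silyl ether
Product: 29 methyl (1R,2S,5E)-2-[(2Z,4E)-1,6-dihydroxy-6-methylhepta-2,4-dien-2-yl]-5-methyl-9-methylidenecyclonon-5-ene-1-carboxylate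
Conditions: HF·pyridine, pyridine, THF, 0 °C to rt
Reagents that add atoms: none
Why: Buffered fluoride desilylation removes both silyl ethers without isomerising the β,γ-unsaturated ester or ionising the tertiary dienyl alcohol.

Step 18
Reactants: 29 diol
Product: 30 methyl (1R,2S,5E)-2-[(2Z,4E)-1-acetoxy-6-hydroxy-6-methylhepta-2,4-dien-2-yl]-5-methyl-9-methylidenecyclonon-5-ene-1-carboxylate
Conditions: Ac2O (1.5 equiv), pyridine, CH2Cl2, 0 °C
Reagents that add atoms: acetic anhydride, CC(=O)OC(C)=O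
Why: Chemoselective acylation acetylates the primary allylic hydroxyl, while the hindered tertiary alcohol does not react in the absence of DMAP.

**Compound list**

1 | pent-4-yn-1-ol | C#CCCCO | starting material
2 | dimethyl[(E)-5-(dimethylaluminiooxy)-2-methylpent-1-en-1-yl]alane | C[Al](C)OCCC/C(C)=C/[Al](C)C | intermediate
3 | (E)-5-iodo-4-methylpent-4-en-1-ol | OCCC/C(C)=C/I | intermediate
4 | (E)-5-iodo-4-methylpent-4-enal | O=CCC/C(C)=C/I | intermediate
5 | (R)-4-benzyloxazolidin-2-one | O=C1N[C@H](Cc2ccccc2)CO1 | starting material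
6 | bromoacetyl bromide | BrCC(Br)=O | starting material
7 | N-lithio-(R)-4-benzyloxazolidin-2-one | [Li]N1[C@H](Cc2ccccc2)COC1=O | intermediate
8 | (R)-4-benzyl-3-(bromoacetyl)oxazolidin-2-one | BrCC(=O)N1[C@H](Cc2ccccc2)COC1=O | intermediate
9 | diethyl {2-[(R)-4-benzyl-2-oxooxazolidin-3-yl]-2-oxoethyl}phosphonate | CCOP(=O)(OCC)CC(=O)N1[C@H](Cc2ccccc2)COC1=O | intermediate
10 | (R)-4-benzyl-3-[(2E,6E)-7-iodo-6-methylhepta-2,6-dienoyl]oxazolidin-2-one | O=C(/C=C/CC/C(C)=C/I)N1[C@H](Cc2ccccc2)COC1=O | intermediate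
11 | 2-methylbut-3-yn-2-ol | CC(C)(O)C#C | starting material
12 | triethyl[(2-methylbut-3-yn-2-yl)oxy]silane | CC[Si](CC)(CC)OC(C)(C)C#C | intermediate
13 | triethyl{[(3E)-2-methyl-4-(4,4,5,5-tetramethyl-1,3,2-dioxaborolan-2-yl)but-3-en-2-yl]oxy}silane | CC[Si](CC)(CC)OC(C)(C)/C=C/B1OC(C)(C)C(C)(C)O1 | intermediate
14 | prop-2-yn-1-ol | C#CCO | starting material
15 | (E)-2,3-dibromoprop-2-en-1-ol | OC/C(Br)=C\Br | intermediate
16 | tert-butyl{[(E)-2,3-dibromoprop-2-en-1-yl]oxy}dimethylsilane | CC(C)(C)[Si](C)(C)OC/C(Br)=C\Br | intermediate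
17 | (2E,4E)-2-bromo-1-(TBSO)-6-methyl-6-(TESO)hepta-2,4-diene | CC(C)(C)[Si](C)(C)OC/C(Br)=C\C=C\C(C)(C)O[Si](CC)(CC)CC | intermediate
18 | [(2Z,4E)-1-(TBSO)-6-methyl-6-(TESO)hepta-2,4-dien-2-yl]lithium (Li trans to C-4) | CC(C)(C)[Si](C)(C)OC/C([Li])=C\C=C\C(C)(C)O[Si](CC)(CC)CC | intermediate
19 | [(2E,4E)-1-(TBSO)-6-methyl-6-(TESO)hepta-2,4-dien-2-yl]magnesium bromide (Mg trans to C-4) | CC(C)(C)[Si](C)(C)OC/C([Mg]Br)=C\C=C\C(C)(C)O[Si](CC)(CC)CC | intermediate
20 | (R)-4-benzyl-3-{(3S,6E)-7-iodo-6-methyl-3-[(2Z,4E)-1-(TBSO)-6-methyl-6-(TESO)hepta-2,4-dien-2-yl]hept-6-enoyl}oxazolidin-2-one | O=C(C[C@H](CC/C(C)=C/I)/C(CO[Si](C)(C)C(C)(C)C)=C/C=C/C(C)(C)O[Si](CC)(CC)CC)N1[C@H](Cc2ccccc2)COC1=O | intermediate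
21 | acrolein (prop-2-enal) | C=CC=O | starting material
22 | dibutylboron (Z)-enolate of 20 | CCCCB(CCCC)O/C(=C\[C@H](CC/C(C)=C/I)/C(CO[Si](C)(C)C(C)(C)C)=C/C=C/C(C)(C)O[Si](CC)(CC)CC)N1[C@H](Cc2ccccc2)COC1=O | intermediate
23 | (R)-4-benzyl-3-{(2R,3S,6E)-2-[(1S)-1-hydroxyprop-2-en-1-yl]-7-iodo-6-methyl-3-[(2Z,4E)-1-(TBSO)-6-methyl-6-(TESO)hepta-2,4-dien-2-yl]hept-6-enoyl}oxazolidin-2-one | C=C[C@H](O)[C@@H]([C@H](CC/C(C)=C/I)/C(CO[Si](C)(C)C(C)(C)C)=C/C=C/C(C)(C)O[Si](CC)(CC)CC)C(=O)N1[C@H](Cc2ccccc2)COC1=O | intermediate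
24 | methyl (2R,3S,6E)-2-[(1S)-1-hydroxyprop-2-en-1-yl]-7-iodo-6-methyl-3-[(2Z,4E)-1-(TBSO)-6-methyl-6-(TESO)hepta-2,4-dien-2-yl]hept-6-enoate | C=C[C@H](O)[C@@H]([C@H](CC/C(C)=C/I)/C(CO[Si](C)(C)C(C)(C)C)=C/C=C/C(C)(C)O[Si](CC)(CC)CC)C(=O)OC | intermediate
25 | methyl (2R,3S,6E)-2-[(1S)-3-(9-BBN-9-yl)-1-(9-BBN-9-yloxy)propyl]-7-iodo-6-methyl-3-[(2Z,4E)-1-(TBSO)-6-methyl-6-(TESO)hepta-2,4-dien-2-yl]hept-6-enoate | B1(C2CCCC1CCC2)CC[C@H](OB1C2CCCC1CCC2)[C@@H]([C@H](CC/C(C)=C/I)/C(CO[Si](C)(C)C(C)(C)C)=C/C=C/C(C)(C)O[Si](CC)(CC)CC)C(=O)OC | intermediate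
26 | methyl (1R,2S,5E,9S)-9-hydroxy-5-methyl-2-[(2Z,4E)-1-(TBSO)-6-methyl-6-(TESO)hepta-2,4-dien-2-yl]cyclonon-5-ene-1-carboxylate | O[C@H]1CC/C=C(\C)CC[C@H](/C(=C/C=C/C(C)(C)O[Si](CC)(CC)CC)CO[Si](C)(C)C(C)(C)C)[C@H]1C(=O)OC | intermediate
27 | methyl (1R,2S,5E)-5-methyl-9-oxo-2-[(2Z,4E)-1-(TBSO)-6-methyl-6-(TESO)hepta-2,4-dien-2-yl]cyclonon-5-ene-1-carboxylate | O=C1CC/C=C(\C)CC[C@H](/C(=C/C=C/C(C)(C)O[Si](CC)(CC)CC)CO[Si](C)(C)C(C)(C)C)[C@H]1C(=O)OC | intermediate
28 | methyl (1R,2S,5E)-5-methyl-9-methylidene-2-[(2Z,4E)-1-(TBSO)-6-methyl-6-(TESO)hepta-2,4-dien-2-yl]cyclonon-5-ene-1-carboxylate | C=C1CC/C=C(\C)CC[C@H](/C(=C/C=C/C(C)(C)O[Si](CC)(CC)CC)CO[Si](C)(C)C(C)(C)C)[C@H]1C(=O)OC | intermediate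
29 | methyl (1R,2S,5E)-2-[(2Z,4E)-1,6-dihydroxy-6-methylhepta-2,4-dien-2-yl]-5-methyl-9-methylidenecyclonon-5-ene-1-carboxylate | C=C1CC/C=C(\C)CC[C@H](/C(=C/C=C/C(C)(C)O)CO)[C@H]1C(=O)OC | intermediate
30 | methyl (1R,2S,5E)-2-[(2Z,4E)-1-acetoxy-6-hydroxy-6-methylhepta-2,4-dien-2-yl]-5-methyl-9-methylidenecyclonon-5-ene-1-carboxylate | C=C1CC/C=C(\C)CC[C@H](/C(=C/C=C/C(C)(C)O)COC(C)=O)[C@H]1C(=O)OC | target

**Step count**

Total: 18 steps. Longest linear sequence: 11 steps (1 → 3 → 4 → 10 → 20 → 23 → 24 → 26 → 27 → 28 → 29 → 30, steps 1, 2, 5, 11–18). The branches starting from 5, 11 and 14 are equally long.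

**Steps most likely to fail**

Step 14, the macrocyclization. The (E)-cyclononene is strained, so oligomerisation, protodeboronation or β-hydride elimination can compete, and the free hydroxyl consumes borane. The fallback sets out from 24 and returns to the route at 26. Hydroboration–oxidation of the vinyl group (9-BBN, then NaBO3·4H2O) gives methyl (2R,3S,6E)-2-[(1S)-1,3-dihydroxypropyl]-7-iodo-6-methyl-3-[(2Z,4E)-1-(TBSO)-6-methyl-6-(TESO)hepta-2,4-dien-2-yl]hept-6-enoate F5. Appel iodination of its primary hydroxyl (I2, PPh3, imidazole) gives the iodo alcohol F6. A nickel-catalysed intramolecular reductive cross-electrophile coupling of the alkyl iodide with the alkenyl iodide (NiBr2(dme), 4,4′-di-tert-butyl-2,2′-bipyridine, Zn dust, DMA, 2 mM) then closes the same C6–C7 bond without an organoboron intermediate and gives 26.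

Step 16, the methylenation. Ketone 27 is an α-monosubstituted β-keto ester, so enolisation can epimerise C-1 before or during the reaction, and a titanium enolate can consume the reagent; there is little direct precedent for this substrate class. The fallback sets out from 23 and returns at 28, keeping the oxazolidinone on the carboxyl carbon through the critical stage. The same hydroboration and B-alkyl Suzuki macrocyclization applied to 23 gives the ring hydroxy imide F7. DMP oxidation gives the β-keto imide F8, whose C-1 proton is held in the carbonyl plane by allylic 1,3-strain and is configurationally stable. Tebbe methylenation gives the methylidene imide F9. LiOH/H2O2 removes the auxiliary to give the carboxylic acid F10, and Me3SiCHN2 in MeOH/toluene returns to 28.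

Step 11, the conjugate addition. It needs a functionalised 2-metallated diene (risk of silyl migration or decomposition of 18), an excess of the valuable bromide 17, and high facial selectivity. The fallback sets out from 17 and 4 and returns at 20, setting C-2 under catalyst control without an organolithium. Miyaura borylation of 17 (B2pin2, Pd(dppf)Cl2, KOAc, dioxane) gives the dienylboronate F1. Wittig olefination of 4 with Ph3P=CHCO2Me gives methyl (2E,6E)-7-iodo-6-methylhepta-2,6-dienoate F2. Rhodium-catalysed Hayashi–Miyaura 1,4-addition of F1 to F2 ([Rh(OH)(cod)]2, the BINAP antipode that delivers the 3S adduct, dioxane/H2O) gives the β-dienyl ester F3. LiOH hydrolysis gives the acid F4. Its pivaloyl mixed anhydride (PivCl, Et3N) acylates the lithiated oxazolidinone 7 to give 20.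

**Further compounds**

F1 | step 11 | 2-[(2Z,4E)-1-(TBSO)-6-methyl-6-(TESO)hepta-2,4-dien-2-yl]-4,4,5,5-tetramethyl-1,3,2-dioxaborolane | CC(C)(C)[Si](C)(C)OC/C(B1OC(C)(C)C(C)(C)O1)=C\C=C\C(C)(C)O[Si](CC)(CC)CC
F2 | step 11 | methyl (2E,6E)-7-iodo-6-methylhepta-2,6-dienoate | COC(=O)/C=C/CC/C(C)=C/I
F3 | step 11 | methyl (3S,6E)-7-iodo-6-methyl-3-[(2Z,4E)-1-(TBSO)-6-methyl-6-(TESO)hepta-2,4-dien-2-yl]hept-6-enoate | COC(=O)C[C@H](CC/C(C)=C/I)/C(CO[Si](C)(C)C(C)(C)C)=C/C=C/C(C)(C)O[Si](CC)(CC)CC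
F4 | step 11 | (3S,6E)-7-iodo-6-methyl-3-[(2Z,4E)-1-(TBSO)-6-methyl-6-(TESO)hepta-2,4-dien-2-yl]hept-6-enoic acid | OC(=O)C[C@H](CC/C(C)=C/I)/C(CO[Si](C)(C)C(C)(C)C)=C/C=C/C(C)(C)O[Si](CC)(CC)CC
F5 | step 14 | methyl (2R,3S,6E)-2-[(1S)-1,3-dihydroxypropyl]-7-iodo-6-methyl-3-[(2Z,4E)-1-(TBSO)-6-methyl-6-(TESO)hepta-2,4-dien-2-yl]hept-6-enoate | OCC[C@H](O)[C@@H]([C@H](CC/C(C)=C/I)/C(CO[Si](C)(C)C(C)(C)C)=C/C=C/C(C)(C)O[Si](CC)(CC)CC)C(=O)OC
F6 | step 14 | methyl (2R,3S,6E)-2-[(1S)-1-hydroxy-3-iodopropyl]-7-iodo-6-methyl-3-[(2Z,4E)-1-(TBSO)-6-methyl-6-(TESO)hepta-2,4-dien-2-yl]hept-6-enoate | ICC[C@H](O)[C@@H]([C@H](CC/C(C)=C/I)/C(CO[Si](C)(C)C(C)(C)C)=C/C=C/C(C)(C)O[Si](CC)(CC)CC)C(=O)OC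
F7 | step 16 | (R)-4-benzyl-3-{[(1R,2S,5E,9S)-9-hydroxy-5-methyl-2-[(2Z,4E)-1-(TBSO)-6-methyl-6-(TESO)hepta-2,4-dien-2-yl]cyclonon-5-en-1-yl]carbonyl}oxazolidin-2-one | O[C@H]1CC/C=C(\C)CC[C@H](/C(=C/C=C/C(C)(C)O[Si](CC)(CC)CC)CO[Si](C)(C)C(C)(C)C)[C@H]1C(=O)N2[C@H](Cc3ccccc3)COC2=O
F8 | step 16 | (R)-4-benzyl-3-{[(1R,2S,5E)-5-methyl-9-oxo-2-[(2Z,4E)-1-(TBSO)-6-methyl-6-(TESO)hepta-2,4-dien-2-yl]cyclonon-5-en-1-yl]carbonyl}oxazolidin-2-one | O=C1CC/C=C(\C)CC[C@H](/C(=C/C=C/C(C)(C)O[Si](CC)(CC)CC)CO[Si](C)(C)C(C)(C)C)[C@H]1C(=O)N2[C@H](Cc3ccccc3)COC2=O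
F9 | step 16 | (R)-4-benzyl-3-{[(1R,2S,5E)-5-methyl-9-methylidene-2-[(2Z,4E)-1-(TBSO)-6-methyl-6-(TESO)hepta-2,4-dien-2-yl]cyclonon-5-en-1-yl]carbonyl}oxazolidin-2-one | C=C1CC/C=C(\C)CC[C@H](/C(=C/C=C/C(C)(C)O[Si](CC)(CC)CC)CO[Si](C)(C)C(C)(C)C)[C@H]1C(=O)N2[C@H](Cc3ccccc3)COC2=O
F10 | step 16 | (1R,2S,5E)-5-methyl-9-methylidene-2-[(2Z,4E)-1-(TBSO)-6-methyl-6-(TESO)hepta-2,4-dien-2-yl]cyclonon-5-ene-1-carboxylic acid | C=C1CC/C=C(\C)CC[C@H](/C(=C/C=C/C(C)(C)O[Si](CC)(CC)CC)CO[Si](C)(C)C(C)(C)C)[C@H]1C(=O)O
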